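Count each target as two free nucleophile lost and each crossing free base as one regained.

    nucleophile + acid set free ⇌ protonated nucleophile, settled at all times (K1 = 37000 M⁻¹)
    electrophile + nucleophile → acid set free + target (k2 = 8.7 M⁻¹ h⁻¹)
    gas ⇌ free base, rate k3*(csat - [free base]) (k3 = 0.71 h⁻¹, csat = 5.4 mM)
    nucleophile + target → over-reaction product (k4 = 1.4 M⁻¹ h⁻¹)
    acid set free + free base ⇌ salt of the base, settled at all times (K5 = 4.3 × 10⁵ M⁻¹)

electrophile 20 mM; protonated nucleophile 1.80 equiv; gas 5.4 mM (held); time 15 h

- delta: doubling the saturation concentration of gas, all else as stated
- epsilon: doubling the transfer coefficient of step 3, all else as stated

- at the start none of free base is dissolved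
- run time (flask): 15 h

* amount of target at 15 h, in percent of the electrophile charged
* the change that raises the amount of target at 15 h, in percent of the electrophile charged most ("none" if none brings more than 2 percentage points) (delta / epsilon / none)
* amount of target at 15 h, in percent of the electrophile charged, after delta

I took dissolved free base to stay low against saturation, so I reckoned the gas to feed nucleophile at 3.83 mM h⁻¹: I let each free base free one nucleophile from the protonated nucleophile, and each target consume one nucleophile while its acid set free protonated another. In this reckoning nucleophile rose with the feed early on, and later feed and loss balanced. I joined these ends with a lag of 2.87 h and the balance level of nucleophile, the feed divided by 2 times the rate constant of target formation times the electrophile charged: 11.0 mM. The lag is shorter than the run, so I held nucleophile at that level for the time after the lag, a pseudo-first-order loss of electrophile with exponent 1.16. With over-reaction in series, this gave 61.6% target. Delta and epsilon each raised my feed to twice its value, giving 70.3% for both, so my reckoning could not rank them.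

The forecast gave 62% (56% to 67%), chose delta and gave 70% after it (63% to 76%), holding that “the saturation change keeps a larger driving force once free base builds up”.

The simulation gave 61.4%, chose delta with a gain of 7.6 percentage points against 5.9 points for epsilon, and gave 69.0% after delta.

In this flask, nucleophile stood at 4.45 mM after 1.50 h, where the joined curve gives 4.48 mM, and at 10.5 mM after 15.0 h, against the balance level of 11.0 mM, with free base then at 3.41 mM, while target was then made 3.19 times faster than it was used up, each step taken net. For the neighbour charged with 50 mM of electrophile, I reckoned a balance level of 4.41 mM, against 6.49 mM of nucleophile in that flask after 15.0 h, and the same reckoning with its lag of 1.15 h and exponent 0.531 gave 39.3% target, where that flask held 44.7%.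

(The numbers are assumed; the result is computed.)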